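## The problem

The target is an open-chain diketone capped by a 2,4-dihydroxyphenyl group. With the chain numbered from the aryl ketone carbon C1 to the gem-dimethyl alkene carbon C11, no ring has to be built, and the task is to join fragments along C1–C11 in a workable order. The only stereocentre is the all-carbon quaternary carbon C3, which carries methyl, vinyl and two methylene arms (C2 and C4) that differ only beyond their first atom. Nothing else in the molecule can relay chirality to it, so it must be set by a catalyst or by transfer from a sacrificial centre, and it cannot be corrected later. The C6=C7 alkene is trisubstituted and E, which calls for a stereodefined alkenyl partner and not for olefination with a branched reagent. The C8 methylene lies between this alkene and the C9 ketone, itself conjugated to C10=C11, so acid or base will draw C6=C7 into conjugation; the C9 carbonyl should therefore appear last and under neutral conditions. The resorcinol hydroxyls must be masked through the organometallic steps and unmasked without strong acid, and the vinyl group on C3 excludes hydroboration, ozonolysis and hydrogenation and makes a radical or cation at C2 or C4 liable to 1,2-vinyl migration. The enabling feature is that C3 with its methyl, its vinyl and the C2 methylene is the tertiary allylic carbon of isoprene monoepoxide with its CH2–O arm, so the C3–C4 bond can be made by attack of a malonate on the π-allylpalladium species from the racemic epoxide.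

## Retrosynthesis

**C9 carbonyl and phenol masks.** Target 25 is traced to triol 24 by returning C9 to the carbinol level, and 24 to the tris-silyl ether 23. No skeletal bond is cut. The reason is that the C8 methylene is acidified only once C9 is a ketone. Oxidising first and desilylating last would expose the skipped dienone to fluoride, whereas the chosen order exposes it to nothing after it is formed. The forward reaction must pick the allylic carbinol of 24 out from two free phenols.

**C5–C6.** Compound 23 is cut between sp3 C5 and sp2 C6 into primary iodide 16 (used as its zinc derivative 22) and alkenyl iodide 21. The neighbouring cuts are worse. Making C6=C7 by olefination would need a branched partner with weak E control, C4–C5 lies next to the quaternary carbon, and C7–C8 or C8–C9 would form bonds at the doubly activated methylene. The cut gives a C1–C5 piece carrying the arene and the stereocentre and a C6–C11 piece carrying the alkene geometry. The forward coupling must keep that geometry and tolerate the aryl ketone.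

**C6–C11 fragment.** Iodide 21 comes from alkyne 19 by syn addition of methyl and metal (alane 20) and iodination, which cuts the C7–methyl bond and fixes E. Ether 19 comes from alcohol 18, and 18 from 3-methylbut-2-enal 17 by forming C8–C9 with a three-carbon propargyl nucleophile. The forward reactions need 1,2-addition to the enal and terminal regiochemistry in the carbometalation.

**C1–aryl.** Iodide 16 comes from alcohol 15, 15 from benzylic carbinol 14, and 14 from lactol 10 and aryl bromide 12 (through Grignard reagent 13); 12 comes from 4-bromoresorcinol 11. The alternative cut at C1–C2 would need a carbanion or radical at C2, which is neopentyl and adjacent to the vinyl-bearing carbon. Lactol 10 holds the C1 aldehyde and the C5 hydroxyl in one function, so C5 needs no protecting group at this stage. The forward reactions need an aryl metal that tolerates an ortho silyloxy group and an oxidant that takes the benzylic carbinol beside a primary one.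

**C1–C2.** Lactol 10 comes from enol ether 9 and this from aldehyde 8, a one-carbon olefination at C2; 8 comes from mono-silyl ether 7, diol 6 and lactone 5. Because C2 is neopentyl, displacement there is closed and carbonyl chemistry is the only entry; 8 has no α-hydrogen and cannot epimerise. The two hydroxyls of 6 differ sterically, so one silyl group suffices, and it leaves in the acid treatment that unmasks C1. The forward reactions need selective silylation of the C5 hydroxyl and a Wittig reaction on a hindered aldehyde.

**C3–C4 (key cut).** Lactone 5 comes from lactone ester 4 and hydroxy malonate 3, and 3 from racemic isoprene monoepoxide 1 and dimethyl malonate 2. In 5 the carbonyl carbon is C5 and the ring O–CH2 is C2, so the two arms of C3 are different from the outset. A cut at C2–C3 or at C3–methyl would require a hard nucleophile at a hindered acceptor. The C3–C4 cut uses a soft stabilised carbon acid, the class known to attack ionised 1 at the tertiary terminus. The forward reaction must deliver branched regioselectivity and one enantiomer from a racemate.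

## Roads not taken

**Alternative 1:** The cut is the C1–O bond of a seven-membered lactone, so that C1–C6 come from the ring of the prochiral ketone 4-methyl-4-vinylcyclohexan-1-one A1. In the forward step a flavin-dependent Baeyer–Villiger monooxygenase inserts oxygen into one of the two enantiotopic carbonyl–methylene bonds and gives (R)-5-methyl-5-vinyloxepan-2-one A2.
- Merits: no carbon–carbon bond is made at the congested carbon in the asymmetric step; A2 holds six chain carbons with both ends oxygenated and different; the C1 alkoxy end maps onto the aryl ketone without the one-carbon homologation that the chosen plan needs in steps 5 and 6.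
- Weak points: the enzyme must tell methyl from vinyl at a carbon remote from the carbonyl with no polar handle, which cannot be predicted; A1 is not a commodity and its quaternary carbon must first be built; C6 emerges as a carboxyl carbon and must become the sp2 CH of an E-trisubstituted alkene, by a branched olefination or an alkyne detour.
- Comparison: this road is better in how much of the chain the key product holds and in sparing the homologation. The chosen plan sets against this that quaternary carbon and configuration arise together in step 1 from two commodity chemicals, and that the alkene geometry comes from the prefabricated iodide 21.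

**Alternative 2:** The cut is C2–C3, made by [3,3]-shift of the allyl 1-arylvinyl ether (R,E)-{1-[(1-{2,4-bis[(tert-butyldimethylsilyl)oxy]phenyl}vinyl)oxy]-3,7-dimethylocta-2,6-dien-1-yl}dimethyl(phenyl)silane A3. On heating, a chair transition state with the silyl group equatorial should give (R,E)-1-[2,4-bis(tert-butyldimethylsilyloxy)phenyl]-3-[2-(dimethylphenylsilyl)vinyl]-3,7-dimethyloct-6-en-1-one A4, forming C2–C3, the aryl ketone and an E-vinylsilane at once.
- Merits: the aryl ketone and the C1–C3 connection appear in one step, which removes the sequence of steps 5 to 9 of the chosen plan; the terpenoid allyl part supplies C3–C7 with the C7 methyl; chirality transfer in acyclic Claisen rearrangements is dependable.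
- Weak points: the chirality is stoichiometric and must first be installed in an α-silyl allylic carbinol that is prone to Brook rearrangement; the vinyl ether of this hindered carbinol needs an ester methylenation; chair/boat leakage and alkene purity both limit the enantiomeric purity. Afterwards the vinylsilane must be protodesilylated beside an acid-sensitive alkene, and the prenyl terminus must be oxidised at one methyl and extended by an acyl-anion alkylation to build C8–C11.
- Comparison: this road is probably shorter in its longest linear sequence and clearly better at the western end. The chosen plan sets against it catalytic induction from a racemic feedstock, a C6–C11 piece with fixed geometry, and no late allylic C–H oxidation.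

**Alternative 3:** The cut is the C3–methyl bond, followed by scission of the C1–C6 bond of a six-membered ring. A methyl Grignard reagent would add in the 1,4 sense to 3-vinylcyclohex-2-en-1-one A5 under copper catalysis with a chiral N-heterocyclic carbene ligand, giving (R)-3-methyl-3-vinylcyclohexan-1-one A6.
- Merits: the step is catalytic, A5 is close to commercial material, the ring holds C1–C6 in order, and C1 is already a carbonyl carbon.
- Weak points: A5 is an extended acceptor in which 1,6-addition at the vinyl terminus competes, so regiocontrol rests wholly on the ligand, and methyl is the smallest group to transfer. The ring of A6 must then be cleaved toward C6 and not C2 without touching the vinyl group, which excludes ozone. C6 again emerges as a carbonyl carbon that has to become the E-trisubstituted alkene.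
- Comparison: this road equals the chosen plan in being catalytic at the quaternary carbon and is better in delivering C1 at the right oxidation level. The chosen plan sets against it that its regiochemical problem is steered by the substrate's own alkoxide and that 3 carries two different arms without a ring cleavage.

Key step: step 1

Assumption: the (R,R) antipode of the ligand is written for step 1 by analogy with the facial preference of this ligand family toward vinyl epoxides; should 3 form with the opposite configuration, the (S,S) antipode is to be used with no other change.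

## Route

Step 1
Reactants: 1 racemic 2-methyl-2-vinyloxirane; 2 dimethyl malonate
Product: 3 dimethyl 2-[(2R)-1-hydroxy-2-methylbut-3-en-2-yl]malonate
Conditions: Pd2(dba)3·CHCl3 (1 mol %), N,N′-[(1R,2R)-cyclohexane-1,2-diyl]bis[2-(diphenylphosphanyl)benzamide] (3 mol %), CH2Cl2, rt, no added base
Reagents that add atoms: none
Why: Zerovalent palladium opens either enantiomer of 1 with inversion to a zwitterionic π-allylpalladium alkoxide, and the two diastereomeric complexes interconvert by π–σ–π isomerisation through the unsubstituted CH2 terminus faster than either is trapped, so the racemate drains through one complex (dynamic kinetic asymmetric transformation). The alkoxide is the only base present: it deprotonates 2 and, as a hydrogen-bonded ion pair in the non-polar solvent, passes the malonate to the adjacent tertiary terminus, which favours the branched over the linear 1,4-adduct; added base and polar solvent, which would free the nucleophile, are left out. Attack is outer-sphere and anti to palladium, and the ligand pocket leaves one face of the tertiary terminus open, so C3 should be set as (R) by the catalyst alone. Only the C3–C4 bond is formed and no ring is closed. The step needs regioselectivity, secured by the substrate's own alkoxide, and enantioselectivity, secured by fast equilibration together with the ligand. The closest known reaction type is the Tsuji–Trost asymmetric allylic alkylation of isoprene monoepoxide with β-dicarbonyl carbon acids at the tertiary carbon.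

Step 2
Reactants: 3 dimethyl 2-[(2R)-1-hydroxy-2-methylbut-3-en-2-yl]malonate
Product: 5 (S)-4-methyl-4-vinyldihydrofuran-2(3H)-one, via lactone ester 4 (not isolated)
Conditions: PPTS (5 mol %), PhMe, 80 °C; evaporate; LiCl, H2O, DMSO, 150 °C
Reagents that add atoms: none
Why: Acid-catalysed lactonisation of the γ-hydroxy diester gives 4, and Krapcho demethoxycarbonylation removes the remaining ester; the quaternary carbon is not enolisable and the descriptor changes only through the priority rules.

Step 3
Reactants: 5 (S)-4-methyl-4-vinyldihydrofuran-2(3H)-one
Product: 6 (S)-2-methyl-2-vinylbutane-1,4-diol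
Conditions: LiAlH4, THF, 0 °C → rt
Reagents that add atoms: none
Why: Hydride reduction of a lactone to the 1,4-diol; the isolated vinyl group is inert.

Step 4
Reactants: 6 (S)-2-methyl-2-vinylbutane-1,4-diol
Product: 7 (S)-4-[(tert-butyldimethylsilyl)oxy]-2-methyl-2-vinylbutan-1-ol
Conditions: TBSCl (1.05 equiv), imidazole, CH2Cl2, −20 → 0 °C
Reagents that add atoms: tert-butyldimethylsilyl chloride, CC(C)(C)[Si](C)(C)Cl
Why: Selective monosilylation: the C5 hydroxyl is an unhindered primary alcohol and the C2 hydroxyl is neopentyl to the quaternary carbon, so one equivalent of silyl chloride at low temperature should take C5–OH.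

Step 5
Reactants: 7 (S)-4-[(tert-butyldimethylsilyl)oxy]-2-methyl-2-vinylbutan-1-ol
Product: 8 (S)-4-[(tert-butyldimethylsilyl)oxy]-2-methyl-2-vinylbutanal
Conditions: Dess–Martin periodinane, CH2Cl2, 0 °C → rt
Reagents that add atoms: none
Why: Dess–Martin oxidation of a hindered primary alcohol; aldehyde 8 has no α-hydrogen and can neither epimerise nor conjugate.

Step 6
Reactants: 8 (S)-4-[(tert-butyldimethylsilyl)oxy]-2-methyl-2-vinylbutanal
Product: 10 (4R)-4-methyl-4-vinyltetrahydro-2H-pyran-2-ol (anomeric mixture), via enol ether 9 (not isolated)
Conditions: Ph3P(CH2OMe)Cl, KN(SiMe3)2, THF, 0 °C → rt; then 2 M aq. HCl, THF, rt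
Reagents that add atoms: (methoxymethyl)triphenylphosphonium chloride, COC[P+](c1ccccc1)(c1ccccc1)c1ccccc1.[Cl-]; water, O
Why: Wittig methoxymethylenation of the α-quaternary aldehyde gives 9; aqueous acid hydrolyses the enol ether to the C1 aldehyde and cleaves the primary silyl ether in the same pot, and the 5-hydroxy aldehyde closes to the six-membered lactol. Protonation occurs at C2 and the positive charge sits on C1, so no cation arises next to the vinyl-bearing carbon.

Step 7
Reactants: 11 4-bromoresorcinol
Product: 12 1-bromo-2,4-bis[(triisopropylsilyl)oxy]benzene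
Conditions: TIPSCl (2.3 equiv), imidazole, DMF, 40 °C
Reagents that add atoms: triisopropylsilyl chloride, CC(C)[Si](Cl)(C(C)C)C(C)C
Why: Standard silylation of both phenols; the bulky silyl group resists oxygen-to-carbon migration in the ortho-metallated arene, survives the zinc and palladium steps and leaves with fluoride.

Step 8
Reactants: 10 (4R)-4-methyl-4-vinyltetrahydro-2H-pyran-2-ol; 12 1-bromo-2,4-bis[(triisopropylsilyl)oxy]benzene
Product: 14 (3R)-1-{2,4-bis[(triisopropylsilyl)oxy]phenyl}-3-methyl-3-vinylpentane-1,5-diol (both C1 epimers), via aryl Grignard reagent 13 (not isolated)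
Conditions: 12 (3 equiv), Mg turnings (I2-activated), THF, 50 °C; then 10, THF, 0 °C → rt; aq. NH4Cl
Reagents that add atoms: none
Why: Grignard addition to a lactol: the first equivalent of 13 deprotonates 10, whose magnesium alkoxide is in equilibrium with the open-chain aldehyde, and a second equivalent adds to it, giving the 1,5-diol with C5–OH free; the new carbinol centre is unselective and is erased in step 9.

Step 9
Reactants: 14 (3R)-1-{2,4-bis[(triisopropylsilyl)oxy]phenyl}-3-methyl-3-vinylpentane-1,5-diol
Product: 15 (R)-1-{2,4-bis[(triisopropylsilyl)oxy]phenyl}-5-hydroxy-3-methyl-3-vinylpentan-1-one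
Conditions: MnO2 (activated, 15 equiv), CH2Cl2, rt
Reagents that add atoms: none
Why: MnO2 oxidises the activated, electron-rich benzylic carbinol and leaves the saturated primary alcohol untouched.

Step 10
Reactants: 15 (R)-1-{2,4-bis[(triisopropylsilyl)oxy]phenyl}-5-hydroxy-3-methyl-3-vinylpentan-1-one
Product: 16 (S)-1-{2,4-bis[(triisopropylsilyl)oxy]phenyl}-5-iodo-3-methyl-3-vinylpentan-1-one
Conditions: I2, PPh3, imidazole, CH2Cl2, 0 °C
Reagents that add atoms: iodine, II
Why: Appel iodination of the primary alcohol under buffered conditions; the stereocentre is untouched and its descriptor changes only because iodine raises the priority of the C4 arm.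

Step 11
Reactants: 17 3-methylbut-2-enal
Product: 18 racemic 6-methylhept-5-en-1-yn-4-ol
Conditions: propargyl bromide, Zn dust, THF, 0 °C; then 17, −20 → 0 °C; aq. NH4Cl
Reagents that add atoms: propargyl bromide, C#CCBr
Why: Zinc-mediated Barbier-type propargylation: the allenylzinc species adds in the SE2′ sense and 1,2 to the enal to give the homopropargylic alcohol; the carbinol is oxidised later, so its configuration is immaterial.

Step 12
Reactants: 18 racemic 6-methylhept-5-en-1-yn-4-ol
Product: 19 racemic triethyl[(6-methylhept-5-en-1-yn-4-yl)oxy]silane
Conditions: TESCl, imidazole, CH2Cl2, 0 °C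
Reagents that add atoms: chlorotriethylsilane, CC[Si](Cl)(CC)CC
Why: Standard silylation; the silyl ether hides the acidic hydroxyl from the organozinc reagent of step 14 and leaves together with the aryl silyl ethers.

Step 13
Reactants: 19 racemic triethyl[(6-methylhept-5-en-1-yn-4-yl)oxy]silane
Product: 21 racemic (E)-triethyl[(1-iodo-2,6-dimethylhepta-1,5-dien-4-yl)oxy]silane, via alkenylalane 20 (not isolated)
Conditions: Me3Al (2.5 equiv), Cp2ZrCl2 (0.25 equiv), CH2Cl2, 0 °C → rt; then I2, THF, −30 → 0 °C
Reagents that add atoms: trimethylaluminium, C[Al](C)C; iodine, II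
Why: Zirconium-catalysed Negishi carboalumination adds methyl and aluminium syn across the terminal alkyne with aluminium on the terminal carbon, and iodinolysis of 20 with retention gives the (E)-alkenyl iodide, which fixes the C6=C7 geometry.

Step 14
Reactants: 16 (S)-1-{2,4-bis[(triisopropylsilyl)oxy]phenyl}-5-iodo-3-methyl-3-vinylpentan-1-one; 21 racemic (E)-triethyl[(1-iodo-2,6-dimethylhepta-1,5-dien-4-yl)oxy]silane
Product: 23 (3R,6E)-1-{2,4-bis[(triisopropylsilyl)oxy]phenyl}-3,7,11-trimethyl-9-[(triethylsilyl)oxy]-3-vinyldodeca-6,10-dien-1-one (both C9 epimers), via alkylzinc iodide 22 (not isolated)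
Conditions: 16, Zn dust (Me3SiCl-activated), LiCl, THF, 40 °C; then 21 (1.2 equiv), PdCl2(dppf) (5 mol %), THF, rt → 45 °C
Reagents that add atoms: none
Why: Zinc insertion into the primary C–I bond gives 22, an alkylzinc halide of the kind that tolerates ketones, and Negishi coupling with 21 forms C5–C6 with retention of alkene geometry; the carbon–zinc bond is made at C5, separated from the quaternary carbon by C4, so neither cyclisation nor vinyl migration is expected.

Step 15
Reactants: 23 (3R,6E)-1-{2,4-bis[(triisopropylsilyl)oxy]phenyl}-3,7,11-trimethyl-9-[(triethylsilyl)oxy]-3-vinyldodeca-6,10-dien-1-one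
Product: 24 (3R,6E)-1-(2,4-dihydroxyphenyl)-9-hydroxy-3,7,11-trimethyl-3-vinyldodeca-6,10-dien-1-one (both C9 epimers)
Conditions: Bu4NF (4 equiv), THF, 0 °C → rt
Reagents that add atoms: none
Why: Fluoride cleaves the two aryl silyl ethers and the secondary silyl ether in one operation; C9 is still a carbinol here, so the basic fluoride meets no skipped enone.

Step 16
Reactants: 24 (3R,6E)-1-(2,4-dihydroxyphenyl)-9-hydroxy-3,7,11-trimethyl-3-vinyldodeca-6,10-dien-1-one
Product: 25 (R,E)-1-(2,4-dihydroxyphenyl)-3,7,11-trimethyl-3-vinyldodeca-6,10-diene-1,9-dione (CNP0208188.1)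
Conditions: MnO2 (activated, 20 equiv), CH2Cl2–EtOAc, rt
Reagents that add atoms: none
Why: Chemoselective MnO2 oxidation of the allylic C9 carbinol under neutral heterogeneous conditions; the acyl-deactivated resorcinol hydroxyls should not be oxidised, and the C6=C7 bond, only now β,γ to a ketone, is never exposed to acid or base.

## Compound list

1 | racemic 2-methyl-2-vinyloxirane | C=CC1(C)CO1 | starting material
2 | dimethyl malonate | COC(=O)CC(=O)OC | starting material
3 | dimethyl 2-[(2R)-1-hydroxy-2-methylbut-3-en-2-yl]malonate | C=C[C@@](C)(CO)C(C(=O)OC)C(=O)OC | intermediate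
4 | methyl (4R)-4-methyl-2-oxo-4-vinyltetrahydrofuran-3-carboxylate (C3 epimers, not isolated) | C=C[C@@]1(C)COC(=O)C1C(=O)OC | intermediate
5 | (S)-4-methyl-4-vinyldihydrofuran-2(3H)-one | C=C[C@@]1(C)COC(=O)C1 | intermediate
6 | (S)-2-methyl-2-vinylbutane-1,4-diol | C=C[C@@](C)(CO)CCO | intermediate
7 | (S)-4-[(tert-butyldimethylsilyl)oxy]-2-methyl-2-vinylbutan-1-ol | C=C[C@@](C)(CO)CCO[Si](C)(C)C(C)(C)C | intermediate
8 | (S)-4-[(tert-butyldimethylsilyl)oxy]-2-methyl-2-vinylbutanal | C=C[C@@](C)(C=O)CCO[Si](C)(C)C(C)(C)C | intermediate
9 | tert-butyl{[(3S)-5-methoxy-3-methyl-3-vinylpent-4-en-1-yl]oxy}dimethylsilane (E/Z mixture, not isolated) | C=C[C@@](C)(C=COC)CCO[Si](C)(C)C(C)(C)C | intermediate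
10 | (4R)-4-methyl-4-vinyltetrahydro-2H-pyran-2-ol (anomeric mixture) | C=C[C@@]1(C)CC(O)OCC1 | intermediate
11 | 4-bromoresorcinol | Oc1ccc(Br)c(O)c1 | starting material
12 | 1-bromo-2,4-bis[(triisopropylsilyl)oxy]benzene | CC(C)[Si](Oc1ccc(Br)c(O[Si](C(C)C)(C(C)C)C(C)C)c1)(C(C)C)C(C)C | intermediate
13 | {2,4-bis[(triisopropylsilyl)oxy]phenyl}magnesium bromide (not isolated) | CC(C)[Si](Oc1ccc([Mg]Br)c(O[Si](C(C)C)(C(C)C)C(C)C)c1)(C(C)C)C(C)C | intermediate
14 | (3R)-1-{2,4-bis[(triisopropylsilyl)oxy]phenyl}-3-methyl-3-vinylpentane-1,5-diol (both C1 epimers) | C=C[C@](C)(CCO)CC(O)c1ccc(O[Si](C(C)C)(C(C)C)C(C)C)cc1O[Si](C(C)C)(C(C)C)C(C)C | intermediate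
15 | (R)-1-{2,4-bis[(triisopropylsilyl)oxy]phenyl}-5-hydroxy-3-methyl-3-vinylpentan-1-one | C=C[C@](C)(CCO)CC(=O)c1ccc(O[Si](C(C)C)(C(C)C)C(C)C)cc1O[Si](C(C)C)(C(C)C)C(C)C | intermediate
16 | (S)-1-{2,4-bis[(triisopropylsilyl)oxy]phenyl}-5-iodo-3-methyl-3-vinylpentan-1-one | C=C[C@](C)(CCI)CC(=O)c1ccc(O[Si](C(C)C)(C(C)C)C(C)C)cc1O[Si](C(C)C)(C(C)C)C(C)C | intermediate
17 | 3-methylbut-2-enal | CC(C)=CC=O | starting material
18 | racemic 6-methylhept-5-en-1-yn-4-ol | C#CCC(O)C=C(C)C | intermediate
19 | racemic triethyl[(6-methylhept-5-en-1-yn-4-yl)oxy]silane | C#CCC(O[Si](CC)(CC)CC)C=C(C)C | intermediate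
20 | (E)-dimethyl{2,6-dimethyl-4-[(triethylsilyl)oxy]hepta-1,5-dien-1-yl}alane (racemic, not isolated) | C[Al](C)/C=C(\C)CC(O[Si](CC)(CC)CC)C=C(C)C | intermediate
21 | racemic (E)-triethyl[(1-iodo-2,6-dimethylhepta-1,5-dien-4-yl)oxy]silane | I/C=C(\C)CC(O[Si](CC)(CC)CC)C=C(C)C | intermediate
22 | [(3S)-5-{2,4-bis[(triisopropylsilyl)oxy]phenyl}-3-methyl-5-oxo-3-vinylpentyl]zinc iodide (not isolated) | C=C[C@](C)(CC[Zn]I)CC(=O)c1ccc(O[Si](C(C)C)(C(C)C)C(C)C)cc1O[Si](C(C)C)(C(C)C)C(C)C | intermediate
23 | (3R,6E)-1-{2,4-bis[(triisopropylsilyl)oxy]phenyl}-3,7,11-trimethyl-9-[(triethylsilyl)oxy]-3-vinyldodeca-6,10-dien-1-one (both C9 epimers) | C=C[C@](C)(CC/C=C(\C)CC(O[Si](CC)(CC)CC)C=C(C)C)CC(=O)c1ccc(O[Si](C(C)C)(C(C)C)C(C)C)cc1O[Si](C(C)C)(C(C)C)C(C)C | intermediate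
24 | (3R,6E)-1-(2,4-dihydroxyphenyl)-9-hydroxy-3,7,11-trimethyl-3-vinyldodeca-6,10-dien-1-one (both C9 epimers) | C=C[C@](C)(CC/C=C(\C)CC(O)C=C(C)C)CC(=O)c1ccc(O)cc1O | intermediate
25 | (R,E)-1-(2,4-dihydroxyphenyl)-3,7,11-trimethyl-3-vinyldodeca-6,10-diene-1,9-dione | C=C[C@](C)(CC/C=C(\C)CC(=O)C=C(C)C)CC(=O)c1ccc(O)cc1O | target

## Step count and least certain steps

Total: 16 steps. Longest linear sequence: 12 steps (steps 1–6, 8–10 and 14–16).

**Step 1 (key step).** The malonate anion may escape the alkoxide ion pair and attack the unsubstituted terminus, leaking to the linear 1,4-adduct; trapping may also outrun π–σ–π equilibration and erode the enantiomeric purity. A minor linear adduct would be shed at step 2, since it cannot close to a five-membered lactone, but low enantiomeric purity cannot be repaired later. The fallback sets out from 1 and comes back at 5. Racemic 1 would be alkylated under the same catalyst with Meldrum's acid in place of 2; this carbon acid is fully deprotonated by the alkoxide and its anion is a weaker nucleophile, so pairing is tighter and attack slower relative to equilibration. The adduct 5-[(2R)-1-hydroxy-2-methylbut-3-en-2-yl]-2,2-dimethyl-1,3-dioxane-4,6-dione F1 should close on itself with loss of acetone to (4R)-4-methyl-2-oxo-4-vinyltetrahydrofuran-3-carboxylic acid F2, and warming F2 would expel carbon dioxide and give 5.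

**Step 8.** Ring opening of the magnesium lactolate may be slow, enolisation of the aldehyde may compete, the ortho silyl group may migrate from oxygen to carbon on prolonged warming of 13, and the electron-rich benzylic carbinol of 14 may ionise during work-up. The fallback sets out from 10 and comes back at 15, replacing carbonyl addition and oxidation by acyl substitution. Lactol 10 would be oxidised (TEMPO, PhI(OAc)2) to (R)-4-methyl-4-vinyltetrahydro-2H-pyran-2-one F3 and opened with N,O-dimethylhydroxylamine hydrochloride and iPrMgCl to (R)-5-hydroxy-N-methoxy-N,3-dimethyl-3-vinylpentanamide F4. The aryllithium made from 12 by bromine–lithium exchange at −78 °C (two equivalents, the first consumed by the hydroxyl) would then add to give 15 directly, with no benzylic carbinol on the way.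

**Step 14.** Zinc insertion may be slow or incomplete, the carbon–zinc bond may add to the C1 ketone through a five-membered ring, or β-hydride elimination may follow transmetalation. The fallback sets out from 16 and 21 and comes back at 23: a nickel-catalysed reductive cross-electrophile coupling (NiCl2(dme), 4,4′-di-tert-butyl-2,2′-bipyridine, Mn powder, DMA) joins the two iodides directly without a preformed organometallic and tolerates the ketone. It makes no new compound.

**Step 16.** The phenols may be oxidised or held on the oxide surface, the hindered secondary allylic carbinol may react slowly, or C6=C7 may migrate into conjugation on the solid. The fallback sets out from 23 and comes back at 25, reversing the order of unmasking. The secondary silyl ether alone would be removed with PPTS in MeOH to give (3R,6E)-1-{2,4-bis[(triisopropylsilyl)oxy]phenyl}-9-hydroxy-3,7,11-trimethyl-3-vinyldodeca-6,10-dien-1-one F5. Buffered Dess–Martin oxidation would give (R,E)-1-{2,4-bis[(triisopropylsilyl)oxy]phenyl}-3,7,11-trimethyl-3-vinyldodeca-6,10-diene-1,9-dione F6, and acetic acid-buffered Bu4NF would release the phenols to give 25.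

## Further compounds

F1 | step 1 | 5-[(2R)-1-hydroxy-2-methylbut-3-en-2-yl]-2,2-dimethyl-1,3-dioxane-4,6-dione | C=C[C@@](C)(CO)C1C(=O)OC(C)(C)OC1=O
F2 | step 1 | (4R)-4-methyl-2-oxo-4-vinyltetrahydrofuran-3-carboxylic acid (C3 epimers) | C=C[C@@]1(C)COC(=O)C1C(=O)O
F3 | step 8 | (R)-4-methyl-4-vinyltetrahydro-2H-pyran-2-one | C=C[C@@]1(C)CC(=O)OCC1
F4 | step 8 | (R)-5-hydroxy-N-methoxy-N,3-dimethyl-3-vinylpentanamide | C=C[C@](C)(CCO)CC(=O)N(C)OC
F0 | step 14 | none | none
F5 | step 16 | (3R,6E)-1-{2,4-bis[(triisopropylsilyl)oxy]phenyl}-9-hydroxy-3,7,11-trimethyl-3-vinyldodeca-6,10-dien-1-one (both C9 epimers) | C=C[C@](C)(CC/C=C(\C)CC(O)C=C(C)C)CC(=O)c1ccc(O[Si](C(C)C)(C(C)C)C(C)C)cc1O[Si](C(C)C)(C(C)C)C(C)C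
F6 | step 16 | (R,E)-1-{2,4-bis[(triisopropylsilyl)oxy]phenyl}-3,7,11-trimethyl-3-vinyldodeca-6,10-diene-1,9-dione | C=C[C@](C)(CC/C=C(\C)CC(=O)C=C(C)C)CC(=O)c1ccc(O[Si](C(C)C)(C(C)C)C(C)C)cc1O[Si](C(C)C)(C(C)C)C(C)C
A1 | alternative 1 | 4-methyl-4-vinylcyclohexan-1-one | C=CC1(C)CCC(=O)CC1
A2 | alternative 1 | (R)-5-methyl-5-vinyloxepan-2-one | O=C1CC[C@@](C)(C=C)CCO1
A3 | alternative 2 | (R,E)-{1-[(1-{2,4-bis[(tert-butyldimethylsilyl)oxy]phenyl}vinyl)oxy]-3,7-dimethylocta-2,6-dien-1-yl}dimethyl(phenyl)silane | C=C(O[C@H]([Si](C)(C)c1ccccc1)/C=C(\C)CCC=C(C)C)c1ccc(O[Si](C)(C)C(C)(C)C)cc1O[Si](C)(C)C(C)(C)C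
A4 | alternative 2 | (R,E)-1-[2,4-bis(tert-butyldimethylsilyloxy)phenyl]-3-[2-(dimethylphenylsilyl)vinyl]-3,7-dimethyloct-6-en-1-one | C[Si](C)(c1ccccc1)/C=C/[C@](C)(CCC=C(C)C)CC(=O)c1ccc(O[Si](C)(C)C(C)(C)C)cc1O[Si](C)(C)C(C)(C)C
A5 | alternative 3 | 3-vinylcyclohex-2-en-1-one | C=CC1=CC(=O)CCC1
A6 | alternative 3 | (R)-3-methyl-3-vinylcyclohexan-1-one | O=C1C[C@](C)(C=C)CCC1
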